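## Structural features

The target (13) is a diaryl ether of two benzene rings with no other ring. Ring A is a methyl benzoate (ester at C1) with a prenyl ether at C2, a methyl group at C4 and the bridging oxygen at C6. Ring B carries that oxygen at C1', a hydroxymethyl group at C2' and methoxy groups at C4' and C6'. The two ring B methoxy groups are meta to each other, and the bridging oxygen is ortho to one (C6') and para to the other (C4'). The molecule has no stereocentre, no stereogenic double bond and no configurationally stable axis. The only stereocentres in the route are the adjacent C1' and C2' of a transient cyclohexanedione, and they are erased again.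

The fragile groups are the aryl prenyl ether (acid, electrophilic halogen, palladium hydride, heat), the benzylic alcohol ortho to an aryloxy group (acid-promoted substitution, oxidation) and the ester between two oxygens, which is shielded from external nucleophiles but exposed to a carbanion on an ortho side chain. The real difficulty is the C6–O–C1' bond: it is flanked by three ortho substituents on two electron-rich rings, which makes SNAr or copper coupling unattractive. A second difficulty is telling four phenolic oxygens apart (two methyl, one prenyl, one aryl).

The key step exploits the meta relationship of the C4' and C6' oxygens. One oxidation level down, ring B is a cyclohexane-1,3-dione in which C1' is alpha to the C6' carbonyl and C2' is a beta carbon. The O–C1' bond can therefore be made by SN2 at an sp3 carbon, and the ring is then closed around it through C1'–C2' and C4'–C5'.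

## Logic of the disconnections

13 ⇒ 12. The O–Si bond on the C2' hydroxymethyl oxygen is cut (protecting-group disconnection). A free primary alcohol would become benzylic in the aromatisation and be oxidised there, so it is masked through steps 3 to 6. There is no skeletal gain, but all earlier steps are freed from an alcohol. The forward fluoride cleavage must spare the methyl ester and the prenyl ether, and the liberated alkoxide must not attack the ring A ester.

12 ⇒ 10 + 11. The O–CH2 bond of the prenyl ether at C2 of ring A is cut. The prenyl group is the most fragile part and cannot pass the oxidation of step 4, so it is attached after ring B is aromatic and methylated. The gain is that five carbons come from a purchasable halide. The forward step must O-alkylate a chelated, flanked phenol without C-alkylation and without acid.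

10 ⇒ 9. The O–CH3 bonds at C4' and C6' are cut. These oxygens are the former dione carbonyl oxygens and appear as free phenols. Ring B becomes a plain resorcinol. Two free phenols must be methylated while the ring A hydroxyl is left alone; the distinction rests on the hydrogen bond of that hydroxyl to the ester carbonyl.

9 ⇒ 8. No skeletal bond is cut; two hydrogens are added back at C1' and C2'. Ring B becomes a 1,3-dione in which C1' is sp3, bears the ether oxygen and is alpha to a ketone. Enolate chemistry becomes available, and the two stereocentres that appear are of no consequence. The forward oxidation must remove exactly these two hydrogens without reductive or eliminative loss of the aryloxy group (loss of the ring A phenol would also aromatise ring B), without halogenating ring A and with the silyl ether intact.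

8 ⇒ 3 + 6 (through 7). C1'–C2' is cut as a conjugate addition and C4'–C5' as a Claisen acylation. Ring B shrinks to a three-carbon ketone unit already attached to the ring A oxygen plus a four-carbon acceptor that carries the hydroxymethyl carbon at its final oxidation level. The hindered diaryl ether is no longer a problem. The forward step must enolise at C1' and not at C5', must add to the acceptor faster than the enolate closes onto the ring A ester, and must not destroy the base-sensitive acceptor. The ring A hydroxyl of 3 is deliberately left free so that its phenoxide deactivates the neighbouring ester.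

3 ⇒ 1 + 2. The ring A O–CH2 bond is cut (SN2). Compound 1 is symmetrical, so there is only one mono-ether. The forward step must stop after one alkylation and must not be basic enough to cyclise the product.

6 ⇒ 4 + 5. The C2'=C3' double bond is cut (Wittig). Both partners are purchasable, and a stabilised ylide should give the E-alkene.

## Other disconnections considered

Alternative 1: The cut is the ring A C6–O bond together with the C1–CO2 bond. In the forward step fluoride would release the aryne from the silyl triflate A1 (3-(methoxymethoxy)-5-methyl-2-(trimethylsilyl)phenyl trifluoromethanesulfonate). The caesium phenoxide of A2 (2,4-dimethoxy-6-[(methoxymethoxy)methyl]phenol) would add at C6, distal to the alkoxy group, and the C1 aryl anion would be trapped by carbon dioxide to give the acid A3.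
- In its favour: it is convergent; three contiguous ring A substituents are set in one operation; the regiochemistry follows from aryne polarisation; and an aryne is not sensitive to the hindrance around the ether bond.
- Better than the chosen plan: ring B arrives with its methyl ethers, so no phenol has to be singled out and no oxidation is needed.
- Against it: the aryl anion can be protonated before it is carboxylated; the phenoxide can bind carbon dioxide reversibly and lose nucleophilicity; and A1 and A2 each need several steps.
- After A3 three more operations remain: esterification, acidic removal of two acetal groups next to an activated benzylic position, and prenylation.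
- Comparison: better on structure and convergence, less certain on mechanism (a three-component trapping against a clean intramolecular sink), and clearly longer overall.

Alternative 2: The cuts are the ring A C1–C2 and C5–C6 bonds. In the forward step the aryloxypropiolate A4 would undergo a Diels–Alder reaction with the ketene acetal diene A5, and loss of trimethylsilanol would give the salicylate A6, which is identical with 10.
- In its favour: the polarity is matched (nucleophilic CH2 terminus of A5 to the aryloxy-bearing alkyne carbon) and no oxidant is needed.
- Better than the chosen plan: ring A is born with its chelated hydroxyl already distinguished, so the selective methylation of step 5 is not needed.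
- Equal: the endgame (prenylation, desilylation) is the same.
- Against it: A4 is a push–pull alkyne whose oxygen donor lowers its dienophilicity; it must be made from a hindered 2,6-disubstituted ring B phenol through an ynol ether, which is demanding; and A5 is moisture-sensitive.
- Comparison: the chosen plan avoids preparing any ring B phenol and makes the ether bond on a simple phenol, at the price of an oxidation and a selective alkylation. The alternative has two steps after its key step against four, but considerably more before it.

Alternative 3: The cuts are the ring A C4–C5 and C1–C6 bonds. In the forward step the pyrone ester A7 and the aryl ethynyl ether A8 would give a bridged lactone on heating, which would lose carbon dioxide to give the arene A9.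
- In its favour: the loss of carbon dioxide is irreversible; an electron-poor pyrone is matched with an electron-rich alkyne; and the arene forms directly.
- Equal or better than the chosen plan: there is no oxidation and no selective methylation, and the ring A oxygens are distinguished from the start (benzyl against aryl).
- Against it: aryl ethynyl ethers are thermally labile while pyrone cycloadditions need heat; the 4-benzyloxy donor lowers the electrophilicity of A7; and the regiochemical pairing is plausible but not secured by a strong bias.
- After A9 three steps remain: debenzylation that must spare a benzylic silyl ether, prenylation and desilylation. Neither A7 nor A8 is purchasable.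
- Comparison: similar length after the key step, longer before it, and a thermally more delicate key step than an anionic annulation that ends in a stabilised enolate.

Key step: step 3

Remarks on the design (chemistry):
- Compounds 1, 2, 4, 5 and 11 are taken as purchasable.
- The atom map and oxidation levels of 3, 6 and 8 were checked and are consistent: the C4' and C6' carbonyls of 8 become the two methoxy-bearing carbons, C1' carries the ether oxygen and C2' the protected hydroxymethyl group.
- Compound 8 is racemic. The trans isomer is written; any cis isomer is carried along, because step 4 erases both centres.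
- The base in step 3 is tert-butoxide, which the substrate consumes at once, so no free alkoxide is left to add to or deconjugate 6.
- Two common ways to aromatise such a dione are set aside. Pd on carbon generates palladium hydride that can cleave the alpha-aryloxy ketone C–O bond. Iodine in methanol would put an electrophilic halogen on C1' and produce hydrogen iodide, which threatens the silyl ether.

## Route

Step 1
Reactants: 1 methyl 2,6-dihydroxy-4-methylbenzoate; 2 chloroacetone (1.0 equiv)
Product: 3 methyl 2-hydroxy-4-methyl-6-(2-oxopropoxy)benzoate
Conditions: K2CO3 (1.1 equiv), NaI (10 mol%), acetone, 45 °C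
Reagents that add atoms: none
Why: Williamson ether synthesis (phenoxide SN2 on an alpha-chloro ketone); the symmetrical substrate gives a single mono-ether, and the remaining hydroxyl is hydrogen-bonded to the ester carbonyl, which slows a second alkylation when one equivalent of 2 is used.

Step 2
Reactants: 4 (tert-butyldimethylsilyloxy)acetaldehyde; 5 methyl (triphenylphosphoranylidene)acetate
Product: 6 methyl (E)-4-(tert-butyldimethylsilyloxy)but-2-enoate
Conditions: CH2Cl2, 0 °C to rt
Reagents that add atoms: none
Why: Wittig olefination with a stabilised ylide, which should give the E-alkene predominantly; the silyl ether is inert.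

Step 3
Reactants: 3 methyl 2-hydroxy-4-methyl-6-(2-oxopropoxy)benzoate; 6 methyl (E)-4-(tert-butyldimethylsilyloxy)but-2-enoate (1.5 equiv)
Product: 8 methyl 2-{[(1S*,2S*)-2-[(tert-butyldimethylsilyloxy)methyl]-4,6-dioxocyclohexyl]oxy}-6-hydroxy-4-methylbenzoate (racemic trans isomer), via open-chain Michael adduct 7 (not isolated)
Conditions: KOtBu (2.2 equiv), THF/t-BuOH 10:1, −20 °C to rt; then 1 M HCl (aq), 0 °C, to pH 4
Reagents that add atoms: none
Why: Consecutive Michael–Claisen [3+3] annulation, the known route from substituted acetones and alpha,beta-unsaturated esters to cyclohexane-1,3-diones. The first equivalent of base gives the ring A phenoxide and the second, equilibrating through t-BuOH, gives the enolate at the aryloxy-bearing carbon C1', the more acidic alpha position of the ketone. This enolate adds to the beta carbon of 6 (bond C1'–C2') to give the ester enolate of 7; proton transfer forms the methyl ketone enolate (C5'), which attacks the aliphatic ester carbonyl (bond C4'–C5') in a 6-exo-trig Claisen closure and expels methoxide. The methoxide deprotonates the new 1,3-dione, and this stabilised enolate is the sink that pulls the reversible steps forward. C1' and C2' form without strong bias in the acyclic Michael step, but C1' stays epimerisable next to the C6' carbonyl, so the diequatorial trans isomer should dominate; the product is racemic and both centres are removed in step 4, so no control is needed. Site selectivity (C1' over the methyl group) rests on the acidifying aryloxy group; chemoselectivity against 5-exo Dieckmann attack on the ring A ester rests on the ortho phenoxide, which makes that ester a poorly electrophilic vinylogous carbonate, and on the excess of 6. Methyl esters on both partners and a non-adding base mean that ester exchange and alkoxide conjugate addition to 6 should not matter.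

Step 4
Reactants: 8 methyl 2-{[(1S*,2S*)-2-[(tert-butyldimethylsilyloxy)methyl]-4,6-dioxocyclohexyl]oxy}-6-hydroxy-4-methylbenzoate
Product: 9 methyl 2-{2-[(tert-butyldimethylsilyloxy)methyl]-4,6-dihydroxyphenoxy}-6-hydroxy-4-methylbenzoate
Conditions: Pd(OCOCF3)2 (5 mol%), 2-(dimethylamino)pyridine (10 mol%), TsOH·H2O (20 mol%), O2 (1 atm), DMSO, 80 °C
Reagents that add atoms: none
Why: Dehydrogenative aromatisation of a cyclohexane-1,3-dione to a resorcinol, run as the palladium-catalysed aerobic dehydrogenation of a cyclohexenone (the enol form of the dione) to a phenol: a divalent palladium enolate at C1' or C3' undergoes beta-hydride elimination towards C2', and tautomerisation gives the arene. O2 reoxidises zerovalent palladium, so no palladium hydride accumulates that could cleave the C1'–O bond, no electrophilic halogen touches C1' or ring A, and the primary silyl ether should tolerate the catalytic acid in DMSO.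

Step 5
Reactants: 9 methyl 2-{2-[(tert-butyldimethylsilyloxy)methyl]-4,6-dihydroxyphenoxy}-6-hydroxy-4-methylbenzoate
Product: 10 methyl 2-{2-[(tert-butyldimethylsilyloxy)methyl]-4,6-dimethoxyphenoxy}-6-hydroxy-4-methylbenzoate
Conditions: MeI (2.2 equiv), K2CO3 (2.5 equiv), acetone, rt
Reagents that add atoms: iodomethane, CI
Why: Williamson O-methylation; the two ring B phenols are free and should react at room temperature, whereas the ring A hydroxyl is chelated to the ester carbonyl and needs heat, so a small excess of MeI should stop at the dimethyl ether.

Step 6
Reactants: 10 methyl 2-{2-[(tert-butyldimethylsilyloxy)methyl]-4,6-dimethoxyphenoxy}-6-hydroxy-4-methylbenzoate; 11 1-bromo-3-methylbut-2-ene (prenyl bromide, 1.5 equiv)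
Product: 12 methyl 2-{2-[(tert-butyldimethylsilyloxy)methyl]-4,6-dimethoxyphenoxy}-4-methyl-6-[(3-methylbut-2-en-1-yl)oxy]benzoate
Conditions: K2CO3 (2 equiv), DMF, 50 °C
Reagents that add atoms: none
Why: Williamson alkylation of the chelated phenol under more forcing conditions; K2CO3 in a polar aprotic solvent favours O- over C-alkylation and SN2 over SN2' for a primary allylic bromide, and the temperature is far below that of an aryl prenyl ether Claisen rearrangement.

Step 7
Reactants: 12 methyl 2-{2-[(tert-butyldimethylsilyloxy)methyl]-4,6-dimethoxyphenoxy}-4-methyl-6-[(3-methylbut-2-en-1-yl)oxy]benzoate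
Product: 13 methyl 2-[2-(hydroxymethyl)-4,6-dimethoxyphenoxy]-4-methyl-6-[(3-methylbut-2-en-1-yl)oxy]benzoate (target)
Conditions: Bu4NF (TBAF, 1.2 equiv), AcOH (1.2 equiv), THF, 0 °C to rt
Reagents that add atoms: none
Why: Fluoride-induced cleavage of the Si–O bond, driven by the strong Si–F bond; the AcOH buffer keeps the liberated alkoxide protonated, so the hindered methyl ester is neither hydrolysed nor attacked intramolecularly, and the prenyl ether is inert.

## Compound list

1 | methyl 2,6-dihydroxy-4-methylbenzoate | COC(=O)c1c(O)cc(C)cc1O | starting material
2 | chloroacetone (1-chloropropan-2-one) | CC(=O)CCl | starting material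
3 | methyl 2-hydroxy-4-methyl-6-(2-oxopropoxy)benzoate | COC(=O)c1c(O)cc(C)cc1OCC(C)=O | intermediate
4 | (tert-butyldimethylsilyloxy)acetaldehyde | O=CCO[Si](C)(C)C(C)(C)C | starting material
5 | methyl (triphenylphosphoranylidene)acetate | COC(=O)C=P(c1ccccc1)(c1ccccc1)c1ccccc1 | starting material
6 | methyl (E)-4-(tert-butyldimethylsilyloxy)but-2-enoate | COC(=O)/C=C/CO[Si](C)(C)C(C)(C)C | intermediate
7 | methyl 3-[(tert-butyldimethylsilyloxy)methyl]-4-[3-hydroxy-2-(methoxycarbonyl)-5-methylphenoxy]-5-oxohexanoate (racemic, mixture of diastereomers, not isolated) | COC(=O)CC(CO[Si](C)(C)C(C)(C)C)C(Oc1cc(C)cc(O)c1C(=O)OC)C(C)=O | intermediate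
8 | methyl 2-{[(1S*,2S*)-2-[(tert-butyldimethylsilyloxy)methyl]-4,6-dioxocyclohexyl]oxy}-6-hydroxy-4-methylbenzoate (racemic trans isomer, one enantiomer written) | CC(C)(C)[Si](C)(C)OC[C@@H]1CC(=O)CC(=O)[C@H]1Oc1cc(C)cc(O)c1C(=O)OC | intermediate
9 | methyl 2-{2-[(tert-butyldimethylsilyloxy)methyl]-4,6-dihydroxyphenoxy}-6-hydroxy-4-methylbenzoate | COC(=O)c1c(O)cc(C)cc1Oc1c(CO[Si](C)(C)C(C)(C)C)cc(O)cc1O | intermediate
10 | methyl 2-{2-[(tert-butyldimethylsilyloxy)methyl]-4,6-dimethoxyphenoxy}-6-hydroxy-4-methylbenzoate | COC(=O)c1c(O)cc(C)cc1Oc1c(CO[Si](C)(C)C(C)(C)C)cc(OC)cc1OC | intermediate
11 | 1-bromo-3-methylbut-2-ene (prenyl bromide) | CC(C)=CCBr | starting material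
12 | methyl 2-{2-[(tert-butyldimethylsilyloxy)methyl]-4,6-dimethoxyphenoxy}-4-methyl-6-[(3-methylbut-2-en-1-yl)oxy]benzoate | COC(=O)c1c(OCC=C(C)C)cc(C)cc1Oc1c(CO[Si](C)(C)C(C)(C)C)cc(OC)cc1OC | intermediate
13 | methyl 2-[2-(hydroxymethyl)-4,6-dimethoxyphenoxy]-4-methyl-6-[(3-methylbut-2-en-1-yl)oxy]benzoate | COC(=O)c1c(OCC=C(C)C)cc(C)cc1Oc1c(CO)cc(OC)cc1OC | target

## Step count and least certain steps

Total step count: 7. Longest linear sequence: 6 (steps 1, 3, 4, 5, 6, 7); step 2 is a one-step side branch.

Step 3 (key step). The most likely failure is ring closure of the C1' enolate onto the ring A ester (a five-membered Dieckmann-type closure to a benzofuranone) outrunning the intermolecular conjugate addition; the phenoxide lowers the electrophilicity of that ester but does not remove it. Two further risks are base-induced deconjugation of 6 through gamma-deprotonation, which drains the acceptor, and conjugate addition through the methyl group.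

Fallback, from 3 back to 8 through 7: take the bimolecular C–C bond formation out of basic medium. Compound 3 is silylated with Me3SiOSO2CF3/Et3N to methyl 4-methyl-2-(trimethylsilyloxy)-6-{[(1Z)-2-(trimethylsilyloxy)prop-1-en-1-yl]oxy}benzoate F1 (enol geometry of no consequence). F1 is added to 6 in a Mukaiyama–Michael reaction (TiCl4, CH2Cl2, −78 °C), and aqueous work-up should give 7, now isolated. Claisen closure of 7 with KOtBu in THF then gives 8. In 7 the carbon C1' is tertiary, so a Dieckmann closure from it would have to build a quaternary centre, whereas the methyl ketone enolate closes the six-membered ring unhindered.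

Step 4. The likely failures are:
- stalling of the catalyst because divalent palladium is held as a diketonate chelate by the substrate;
- loss of the ring A phenol from C1', which also aromatises ring B;
- further oxidation of the electron-rich resorcinol;
- partial loss of the silyl group under the acid co-catalyst.

Fallback, from 8 back to 9: aromatise through a silyl dienol ether. Exhaustive silylation of 8 (Me3SiOSO2CF3, Et3N, CH2Cl2, 0 °C) should give methyl 2-{[trans-6-[(tert-butyldimethylsilyloxy)methyl]-2,4-bis(trimethylsilyloxy)cyclohexa-2,4-dien-1-yl]oxy}-4-methyl-6-(trimethylsilyloxy)benzoate F2 (racemic; a double-bond isomer would behave alike). Hydride abstraction with DDQ (CH2Cl2, rt), the usual aromatisation of bis(silyloxy)cyclohexadienes, gives methyl 2-{2-[(tert-butyldimethylsilyloxy)methyl]-4,6-bis(trimethylsilyloxy)phenoxy}-4-methyl-6-(trimethylsilyloxy)benzoate F3. Brief methanolysis (K2CO3, MeOH, 0 °C) cleaves the three aryl silyl ethers, leaves the primary tert-butyldimethylsilyl ether and returns 9.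

Step 5. The likely failure is loss of discrimination between free and chelated phenols (methylation creeping onto the ring A hydroxyl), or sluggish methylation of the C6' hydroxyl next to the bulky aryloxy group, which tempts heating and worsens the first problem.

Fallback, from 9 back to 10: over-alkylate and then dealkylate selectively. Exhaustive methylation (excess MeI, K2CO3, DMF, 60 °C) gives methyl 2-{2-[(tert-butyldimethylsilyloxy)methyl]-4,6-dimethoxyphenoxy}-6-methoxy-4-methylbenzoate F4. BCl3 (1.1 equiv, CH2Cl2, −78 °C) then cleaves only the methyl ether ortho to the ester carbonyl by chelation-directed dealkylation and returns 10.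

Step 1. The likely failures are a second alkylation of the symmetrical diol, self-condensation of 2 under base, and base-induced cyclisation of 3 (enolate attack on the ortho ester) on prolonged heating.

Fallback, from 1 back to 3: etherify without base and unmask the ketone afterwards. Mitsunobu reaction of 1 with 2-methylprop-2-en-1-ol (PPh3, DIAD, THF) should stop at the mono-ether because the remaining hydroxyl is chelated, and gives methyl 2-hydroxy-4-methyl-6-[(2-methylprop-2-en-1-yl)oxy]benzoate F5. Lemieux–Johnson cleavage of the 1,1-disubstituted alkene (OsO4 cat., NaIO4, 2,6-lutidine, dioxane/water) then gives 3.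

## Further compounds

F1 | step 3 | methyl 4-methyl-2-(trimethylsilyloxy)-6-{[(1Z)-2-(trimethylsilyloxy)prop-1-en-1-yl]oxy}benzoate | COC(=O)c1c(O[Si](C)(C)C)cc(C)cc1O/C=C(/C)O[Si](C)(C)C
F2 | step 4 | methyl 2-{[trans-6-[(tert-butyldimethylsilyloxy)methyl]-2,4-bis(trimethylsilyloxy)cyclohexa-2,4-dien-1-yl]oxy}-4-methyl-6-(trimethylsilyloxy)benzoate (racemic, one enantiomer written) | CC(C)(C)[Si](C)(C)OC[C@@H]1C=C(O[Si](C)(C)C)C=C(O[Si](C)(C)C)[C@H]1Oc1cc(C)cc(O[Si](C)(C)C)c1C(=O)OC
F3 | step 4 | methyl 2-{2-[(tert-butyldimethylsilyloxy)methyl]-4,6-bis(trimethylsilyloxy)phenoxy}-4-methyl-6-(trimethylsilyloxy)benzoate | COC(=O)c1c(O[Si](C)(C)C)cc(C)cc1Oc1c(CO[Si](C)(C)C(C)(C)C)cc(O[Si](C)(C)C)cc1O[Si](C)(C)C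
F4 | step 5 | methyl 2-{2-[(tert-butyldimethylsilyloxy)methyl]-4,6-dimethoxyphenoxy}-6-methoxy-4-methylbenzoate | COC(=O)c1c(OC)cc(C)cc1Oc1c(CO[Si](C)(C)C(C)(C)C)cc(OC)cc1OC
F5 | step 1 | methyl 2-hydroxy-4-methyl-6-[(2-methylprop-2-en-1-yl)oxy]benzoate | COC(=O)c1c(O)cc(C)cc1OCC(C)=C
A1 | alternative 1 | 3-(methoxymethoxy)-5-methyl-2-(trimethylsilyl)phenyl trifluoromethanesulfonate | COCOc1cc(C)cc(OS(=O)(=O)C(F)(F)F)c1[Si](C)(C)C
A2 | alternative 1 | 2,4-dimethoxy-6-[(methoxymethoxy)methyl]phenol | COCOCc1cc(OC)cc(OC)c1O
A3 | alternative 1 | 2-{2,4-dimethoxy-6-[(methoxymethoxy)methyl]phenoxy}-6-(methoxymethoxy)-4-methylbenzoic acid | OC(=O)c1c(OCOC)cc(C)cc1Oc1c(COCOC)cc(OC)cc1OC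
A4 | alternative 2 | methyl 3-{2-[(tert-butyldimethylsilyloxy)methyl]-4,6-dimethoxyphenoxy}prop-2-ynoate | COC(=O)C#COc1c(CO[Si](C)(C)C(C)(C)C)cc(OC)cc1OC
A5 | alternative 2 | 3-methyl-1,1-bis(trimethylsilyloxy)buta-1,3-diene | C=C(C)C=C(O[Si](C)(C)C)O[Si](C)(C)C
A6 | alternative 2 | methyl 2-{2-[(tert-butyldimethylsilyloxy)methyl]-4,6-dimethoxyphenoxy}-6-hydroxy-4-methylbenzoate (identical with 10) | COC(=O)c1c(O)cc(C)cc1Oc1c(CO[Si](C)(C)C(C)(C)C)cc(OC)cc1OC
A7 | alternative 3 | methyl 4-(benzyloxy)-6-methyl-2-oxo-2H-pyran-3-carboxylate | COC(=O)C1=C(OCc2ccccc2)C=C(C)OC1=O
A8 | alternative 3 | tert-butyl{[2-(ethynyloxy)-3,5-dimethoxyphenyl]methoxy}dimethylsilane | C#COc1c(CO[Si](C)(C)C(C)(C)C)cc(OC)cc1OC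
A9 | alternative 3 | methyl 2-(benzyloxy)-6-{2-[(tert-butyldimethylsilyloxy)methyl]-4,6-dimethoxyphenoxy}-4-methylbenzoate | COC(=O)c1c(OCc2ccccc2)cc(C)cc1Oc1c(CO[Si](C)(C)C(C)(C)C)cc(OC)cc1OC
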